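At early times the substrate of the south-west run falls along a straight line, so you can replace the curve by one mean slope and carry that slope, per unit of catalyst, to your flask.

the same everywhere: gas 160 mM (held)
- south-west: substrate 1 M; free catalyst 0.14 mol%; run made earlier
- north-west: substrate 1 M; free catalyst 0.32 mol%; run made earlier
- flask: substrate 1.0 M; free catalyst 0.21 mol%; time 10 d

| run | time / d | target / % | substrate / % |
|---|---|---|---|
| south-west | 2.08 | 22.3 | 73.5 |
| south-west | 4.00 | 43.2 | 49.4 |
| south-west | 6.00 | 63.5 | 25.3 |
| south-west | 8.00 | 83.6 | 5.1 |
| south-west | 10.0 | 87.6 | 0 |
| south-west | 12.0 | 88.7 | 0.9 |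
| north-west | 2.08 | 50.4 | 40.8 |
| north-west | 4.00 | 87.2 | 2.4 |
| north-west | 6.00 | 87.7 | 0.9 |
| north-west | 8.00 | 85.2 | 1.0 |
| north-west | 10.0 | 87.7 | 0 |
| north-west | 12.0 | 88.2 | 0 |

(scatter of a reading: 1 percentage point)

1. the target standing at 10 d, as a percentage of the substrate charged
2. the change that raises the amount of target at 10 d, in percent of the substrate charged most ("none" if none brings more than 2 percentage points) (autumn / dawn / midnight / none)
3. amount of target at 10 d, in percent of the substrate charged, after autumn

- autumn: doubling the saturation concentration of gas, all else as stated
- dawn: doubling the amount of free catalyst, all else as stated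
- midnight: doubling the transfer coefficient of the gas, all else as stated

- at the start none of the gas is in solution

Take the south-west substrate between 2.08 d and 6.00 d, at a loading of 0.14 mol%. The mean fall divided by the loading is substrate consumed per catalyst charged per day, the turnover frequency:

turnover frequency = 87.8 d⁻¹

The start of the north-west run, a separate check, gives 88.9 d⁻¹ at 0.32 mol%, so I read the frequency as the same at both loadings. It gives the time at which the straight line reaches zero substrate:

clearing time = one ÷ (turnover frequency × loading)

south-west run: 8.13 d

your flask: 5.42 d

The line runs slightly ahead of the tail: at 8.00 d it leaves 1.63% of the substrate in the south-west run, where the reading is 5.1%.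

Your flask resembles the south-west run, but its line reaches zero sooner, and both lines reach zero before 10 d, so I expect both to stand on the late level of target by then. The south-west target readings from 10.0 d on and the north-west ones from 6.00 d on average 87.5%, with loadings a factor 2.29 apart. I therefore commit to that figure for your flask and expect no useful change; for autumn, which no run tests, I hold the same figure less firmly.

The forecast gives 87.6%, close to my figure, with none as best and 87.6% after autumn, calling the level “stable and independent of loading”.

The flask gives 87.0% at 10 d, 87.0% after autumn and none as best, with substrate at 0% and isomer of the product at 13.0% at that time. At 5.00 d the turnover frequency leaves 7.78% of the substrate in this flask, and it holds 9.45%.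

    gas ⇌ coupling partner, rate k1*(csat - [coupling partner]) (kL = 4.35 × 10⁻⁴ s⁻¹)
    catalyst intermediate B → free catalyst + target (k = 0.00128 s⁻¹)
    coupling partner + catalyst intermediate A → catalyst intermediate B (k = 0.0388 L mol⁻¹ s⁻¹)
    target ⇌ isomer of the product (K = 0.150, k = 5.00 × 10⁻⁵ s⁻¹)
    substrate + free catalyst → catalyst intermediate A (k = 0.0485 L mol⁻¹ s⁻¹)

A neighbouring flask charged with 0.084 mol% has a reckoned clearing time of 13.6 d, later than 10 d, so the reckoning leaves 26.2% of its substrate at that time. The computed flask holds 26% of substrate and 64.2% of target.

The runs are simulated with made-up constants; the scatter is artificial.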